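What is fed into a stirred flask stays in it, so in larch the starting material fed so far must stand as starting material, as target, or as something unread.

| flask | starting material | free enzyme | temperature | remark | time |
|---|---|---|---|---|---|
| larch | 40 mM (fed, over 1.0 h) | 20 µM | 37 °C | run made earlier; the fed solution adds 1.0 times the starting volume |  |
| autumn | 20 mM (fed, over 1.0 h) | 20 µM | 37 °C | the fed solution adds 1.0 times the starting volume | 6.0 h |
| winter | 20 mM | 20 µM | 37 °C | everything together at the start, the whole solution of starting material included, so that from the start the volume is larger by 1.0 times the starting volume | 2.0 h |

larch run (percent of the starting material charged)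

| time / min | target / % | starting material / % |
|---|---|---|
| 12.0 | 13.0 | 6.4 |
| 25.0 | 26.8 | 13.6 |
| 40.0 | 42.7 | 22.4 |
| 50.0 | 52.9 | 27.2 |
| 60.0 | 62.8 | 32.2 |
| 80.0 | 75.6 | 16.9 |

(standard deviation of a reading: 0.3 percentage points)

- charges are per starting volume, the dose included; the dosed solution carries all of it
- percentages count the whole charge, also what has not yet gone in

* the winner by amount of target, in percent of the starting material charged; "neither" if no more than 2 percentage points parts them (autumn / winter / neither)
* how much target is there at the end, in percent of the starting material charged: autumn
* how much target is there at the end, in percent of the starting material charged: winter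

The feed in larch was complete at 60.0 min, and the unread part then stood at 5.00%, but at 80.0 min it stood at 7.50%. It grew faster per minute after the feed than during it. A first-order loss of starting material fits those readings as well, so they did not name the species that lost it, and I booked the loss on target as an assumption.

Its gain, divided by the mean target and the time between those readings, gave 0.108 /h. On that assumption this reading, with the scatter of 0.3 percentage points in it, is the loss constant of target: the fraction of c(target) lost per hour at this enzyme and final volume, a pseudo-first-order constant. Autumn and winter both end at larch's volume and enzyme level, so I carried it over.

In larch, starting material fell much faster than that, so I let target age from its making. Autumn's mean age was the time less half the feed, which gave 55.1%. Winter's age was its whole time, which gave 80.5%. I therefore put winter ahead.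

The forecast, which differed from my reckoning, said neither, with autumn at 93% (80% to 98%) and winter at 92% (82% to 98%), on the words “I assume starting-material loss”.

The winner was winter, with autumn at 52.3% and winter at 79.9%.

    free enzyme → unfolded enzyme (k = 1.74 × 10⁻⁵ /min, Ea = 283 kJ/mol)
    starting material + free enzyme → target + free enzyme, rate k2*[starting material]*[free enzyme]/(1 + ([starting material]/Km2) + ([target]/Kp2)) (6.00 mM, 0.389 mM, k = 1.22 × 10⁵ /M/min, Ea = 39.0 kJ/mol)
    target + free enzyme ⇌ isomer of the product + free enzyme, rate k3*[free enzyme]*[target] forward; the back reaction follows from the equilibrium constant (K = 11.0, k = 209 /M/min, Ea = 50.0 kJ/mol, ΔH = −90.0 kJ/mol)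
    2 starting material → self-condensation product (k = 1.26 × 10⁻⁴ /M/min, Ea = 73.0 kJ/mol)
    (constants at 37 °C)

The unread part was isomer of the product: 47.7% in autumn at 6.00 h and 20.0% in winter at 2.00 h, with self-condensation product at 0% in autumn. With 0.108 /h, autumn's age of 5.50 h had stood for 55.1% of target. Winter left until 8.0 h, its amounts and temperature held, reckons the same way to 42.1%, and that flask held 40.0% of target.

The data were generated by integration on assumed constants; noise was put on by code.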